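**Retrosynthetic overview**

1. The target is genistein (isoflavone) joined from C3' of its ring B to C8 of ring A of apigenin (flavone). Both halves are bought as the natural products, so no ring is formed in the route and the only skeletal bond to make is the C3'–C8'' biaryl bond.
2. That bond is made by a dehydrogenative phenol–arene cross-coupling of two C–H bonds, copying the phenoxyl-radical coupling presumed to join two flavonoid units in biflavonoid biosynthesis.
3. Enabling feature: C3' lies ortho to the 4'-OH of the para-blocked phenol ring B of the isoflavone, where the phenoxyl radical carries its spin. C8'' is the CH of the phloroglucinol-type ring A of the flavone, flanked by O7'' and the pyranone O1'' and para to O5'', its most nucleophilic carbon.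
4. The partners are shaped for cross-selectivity. Apigenin is fully O-methylated (no oxidizable OH, 5-OMe steers attack to C8). Genistein is 7-O-pivaloylated (ring A switched off, 4'-OH the only oxidizable phenol).
5. End game: methanolysis of the pivalate, then BBr3 cleavage of the three methyl ethers.

Key step: step 3

Assumption: the tri-ortho-substituted biaryl axis carries no configurational descriptor in the target and is treated as stereochemically undefined, so the route has no stereocentre to control.

**Route**

Step 1
Reactants: 1 apigenin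
Product: 2 4',5,7-tri-O-methylapigenin (5,7-dimethoxy-2-(4-methoxyphenyl)-4H-chromen-4-one)
Conditions: Me2SO4 (6 equiv), K2CO3 (8 equiv), acetone, reflux, 24 h
Reagents that add atoms: dimethyl sulfate, COS(=O)(=O)OC
Why: Exhaustive Williamson O-methylation; excess reagent and prolonged reflux should also alkylate the hydrogen-bonded 5-OH, and carbonate in acetone favours O- over C-alkylation.

Step 2
Reactants: 3 genistein
Product: 4 7-O-pivaloylgenistein (5-hydroxy-3-(4-hydroxyphenyl)-4-oxo-4H-chromen-7-yl pivalate)
Conditions: PivCl (1.05 equiv), Et3N (1.1 equiv), THF–DMF (4:1), −20 → 0 °C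
Reagents that add atoms: pivaloyl chloride, CC(C)(C)C(Cl)=O
Why: Regioselective O-acylation; 7-OH is a vinylogous carboxylic acid (pKa about 7) and gives the only phenoxide present with one equivalent of base, 4'-OH (pKa about 10) stays largely protonated, and the chelated 5-OH is inert.

Step 3
Reactants: 4 7-O-pivaloylgenistein (1 equiv); 2 4',5,7-tri-O-methylapigenin (3 equiv, excess recovered)
Product: 5 3-{4-hydroxy-3-[5,7-dimethoxy-2-(4-methoxyphenyl)-4-oxo-4H-chromen-8-yl]phenyl}-5-hydroxy-4-oxo-4H-chromen-7-yl pivalate
Conditions: boron-doped diamond anode, Pt cathode, undivided cell, 3 mA cm−2, 2.2 F mol−1 (based on 4), Et3NMe O3SOMe (0.1 M), HFIP–MeOH (82:18), 50 °C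
Reagents that add atoms: none
Why: Anodic one-electron oxidation of 4 in HFIP with loss of the 4'-OH proton gives the ring B phenoxyl radical, whose spin sits on C3'/C5' (C1' is blocked by the chromone); this electrophilic radical is trapped at C8 of the excess arene 2, and a second electron transfer, loss of H8 and tautomerization of the dienone restore both arenes, so the net change is Ar–H + Ar'–H → Ar–Ar' + H2 at the cathode. The closest known reaction type is the anodic dehydrogenative phenol–arene cross-coupling on boron-doped diamond in HFIP/MeOH, the laboratory counterpart of the cytochrome P450 phenol coupling presumed to join the two flavonoid units in biflavonoid biosynthesis. No ring is closed and no stereocentre arises. Chemoselectivity is secured because 4 carries the only oxidizable phenol, its 5-OH being locked in the hydrogen bond to C4=O on an acyl-deactivated ring, while 2 has no free OH, a higher oxidation potential and is shielded by HFIP solvation. Cross- over homo-coupling is secured by the 7-O-pivaloyl group, which makes ring A of 4 a far poorer nucleophile than the 5,7-dimethoxy ring A of 2, and by the excess of 2; the two ortho positions of ring B are equivalent, so that side poses no regiochemical question. Site selectivity on 2 follows the known preference of electrophiles for C8 of 5-O-alkylated 5,7-dioxygenated flavones (para to 5-OMe, ortho to 7-OMe and O1, whereas C6 is wedged between two methoxy groups and C3 and ring B are conjugated to the carbonyl), and a second arylation at C5' is limited by stopping near 2 F per mole.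

Step 4
Reactants: 5 coupled pivalate
Product: 6 3-{4-hydroxy-3-[5,7-dimethoxy-2-(4-methoxyphenyl)-4-oxo-4H-chromen-8-yl]phenyl}-5,7-dihydroxy-4H-chromen-4-one
Conditions: K2CO3 (3 equiv), MeOH, 0 °C → rt, Ar; then 1 M HCl
Reagents that add atoms: none
Why: Base-mediated transesterification; the pivalate of the acidic 7-OH is an activated aryl ester and should be cleaved by methoxide at room temperature, conditions under which methyl ethers and both pyranone rings persist.

Step 5
Reactants: 6 tri-O-methyl biflavonoid
Product: 7 target, 8-[5-(5,7-dihydroxy-4-oxo-4H-chromen-3-yl)-2-hydroxyphenyl]-5,7-dihydroxy-2-(4-hydroxyphenyl)-4H-chromen-4-one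
Conditions: BBr3 (15 equiv), CH2Cl2, −78 °C → rt, 24 h; then ice–water
Reagents that add atoms: none
Why: Lewis-acid cleavage of aryl methyl ethers (BBr3 demethylation, bromide attack on the O-methyl of the boron-complexed ether); the peri 5''-OMe should go first by chelation, and anhydrous ambient-temperature conditions avoid hydrolytic opening of the flavone pyranone.

**Compound list**

1 | apigenin | O=c1cc(-c2ccc(O)cc2)oc2cc(O)cc(O)c12 | starting material
2 | 4',5,7-tri-O-methylapigenin | COc1ccc(cc1)-c1cc(=O)c2c(OC)cc(OC)cc2o1 | intermediate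
3 | genistein | O=c1c(-c2ccc(O)cc2)coc2cc(O)cc(O)c12 | starting material
4 | 7-O-pivaloylgenistein | CC(C)(C)C(=O)Oc1cc(O)c2c(c1)occ(-c1ccc(O)cc1)c2=O | intermediate
5 | 3'-(4',5,7-tri-O-methylapigenin-8-yl)-7-O-pivaloylgenistein | O=c1c(-c2ccc(O)c(-c3c(OC)cc(OC)c4c(=O)cc(-c5ccc(OC)cc5)oc34)c2)coc2cc(OC(=O)C(C)(C)C)cc(O)c12 | intermediate
6 | 3'-(4',5,7-tri-O-methylapigenin-8-yl)genistein | O=c1c(-c2ccc(O)c(-c3c(OC)cc(OC)c4c(=O)cc(-c5ccc(OC)cc5)oc34)c2)coc2cc(O)cc(O)c12 | intermediate
7 | 3'-(apigenin-8-yl)genistein (CNP0142623.0) | O=c1c(-c2ccc(O)c(-c3c(O)cc(O)c4c(=O)cc(-c5ccc(O)cc5)oc34)c2)coc2cc(O)cc(O)c12 | target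

**Step count and risks**

Total steps: 5. Longest linear sequence: 4 (steps 2, 3, 4, 5 from genistein).

Steps most likely to fail:

1. Step 3 (key coupling). The oxidized phenol partner may couple with itself or oligomerize, methanol may trap the oxidized ring B, the arene may react at C6 as well as C8, or a second arylation may occur at C5'. The fallback is a Suzuki–Miyaura coupling, setting out from 2 and 4 and returning at 6.
   - 2 would be iodinated at C8 (I2, CF3CO2Ag, CHCl3, rt) to 8-iodo-4',5,7-tri-O-methylapigenin F1.
   - 4 would be iodinated ortho to its 4'-OH (NIS, cat. TFA, MeCN, 0 °C) to 3'-iodo-7-O-pivaloylgenistein F2.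
   - Miyaura borylation of F2 (B2pin2, PdCl2(dppf), KOAc, dioxane, 85 °C) would give 7-O-pivaloylgenistein 3'-pinacolboronate F3.
   - Coupling of F1 with F3 (Pd(OAc)2, SPhos, K3PO4, dioxane–H2O, 90 °C), during which the activated 7-O-pivalate is hydrolysed, would give 6 directly, and step 5 follows.

2. Step 2 (selective acylation). Acylation may spread to the 4'-OH, or the acyl group may transfer between phenols, eroding regioselectivity. The fallback is a silyl relay, setting out from 3 and returning at 4.
   - Bis-silylation (TBSCl, imidazole, DMF, rt) would give 4',7-bis-O-(tert-butyldimethylsilyl)genistein F4.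
   - Selective methanolysis of the 7-O-silyl ether, the one with the better phenoxide leaving group (K2CO3 0.2 equiv, MeOH, −10 °C), would give 4'-O-(tert-butyldimethylsilyl)genistein F5.
   - Pivaloylation of the now unique reactive 7-OH (PivCl, Et3N, CH2Cl2, 0 °C) would give 4'-O-(tert-butyldimethylsilyl)-7-O-pivaloylgenistein F6.
   - Desilylation (HF·pyridine, THF, 0 °C) would give 4.

3. Step 5 (demethylation). Cleavage of the hindered 7''-OMe may stall, or acid-induced opening and reclosure of the flavone pyranone (Wessely–Moser rearrangement) may shift the linkage from C8 to C6. The fallback replaces the methyl ethers by benzyl ethers, setting out from 1 and 4 and returning at 7.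
   - 1 would be benzylated (BnBr, K2CO3, DMF, 80 °C) to 4',5,7-tri-O-benzylapigenin F7.
   - Anodic coupling of F7 with 4 under the conditions of step 3 would give 3'-(4',5,7-tri-O-benzylapigenin-8-yl)-7-O-pivaloylgenistein F8.
   - Methanolysis (K2CO3, MeOH, rt) would give 3'-(4',5,7-tri-O-benzylapigenin-8-yl)genistein F9.
   - Neutral hydrogenolysis (H2, 10% Pd/C, THF–MeOH, rt) would give 7.

**Further compounds**

F1 | step 3 | 8-iodo-4',5,7-tri-O-methylapigenin | COc1ccc(cc1)-c1cc(=O)c2c(OC)cc(OC)c(I)c2o1
F2 | step 3 | 3'-iodo-7-O-pivaloylgenistein | O=c1c(-c2ccc(O)c(I)c2)coc2cc(OC(=O)C(C)(C)C)cc(O)c12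
F3 | step 3 | 7-O-pivaloylgenistein 3'-pinacolboronate | O=c1c(-c2ccc(O)c(B3OC(C)(C)C(C)(C)O3)c2)coc2cc(OC(=O)C(C)(C)C)cc(O)c12
F4 | step 2 | 4',7-bis-O-(tert-butyldimethylsilyl)genistein | CC(C)(C)[Si](C)(C)Oc1ccc(cc1)-c1coc2cc(O[Si](C)(C)C(C)(C)C)cc(O)c2c1=O
F5 | step 2 | 4'-O-(tert-butyldimethylsilyl)genistein | CC(C)(C)[Si](C)(C)Oc1ccc(cc1)-c1coc2cc(O)cc(O)c2c1=O
F6 | step 2 | 4'-O-(tert-butyldimethylsilyl)-7-O-pivaloylgenistein | CC(C)(C)[Si](C)(C)Oc1ccc(cc1)-c1coc2cc(OC(=O)C(C)(C)C)cc(O)c2c1=O
F7 | step 5 | 4',5,7-tri-O-benzylapigenin | O=c1cc(-c2ccc(OCc3ccccc3)cc2)oc2cc(OCc3ccccc3)cc(OCc3ccccc3)c12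
F8 | step 5 | 3'-(4',5,7-tri-O-benzylapigenin-8-yl)-7-O-pivaloylgenistein | O=c1c(-c2ccc(O)c(-c3c(OCc4ccccc4)cc(OCc4ccccc4)c4c(=O)cc(-c5ccc(OCc6ccccc6)cc5)oc34)c2)coc2cc(OC(=O)C(C)(C)C)cc(O)c12
F9 | step 5 | 3'-(4',5,7-tri-O-benzylapigenin-8-yl)genistein | O=c1c(-c2ccc(O)c(-c3c(OCc4ccccc4)cc(OCc4ccccc4)c4c(=O)cc(-c5ccc(OCc6ccccc6)cc5)oc34)c2)coc2cc(O)cc(O)c12
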